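**Retrosynthetic overview**

1. The target is an achiral octamer; it is unmasked last from its icosamethyl ether 23 by global O-demethylation.
2. The feature the strategy rests on: rings B, D and F (lettered A to H from the 3,5-dihydroxyphenoxy end) are the same benzene with five contiguous oxygens (aryl ethers at C1 and C2, H at C3, hydroxyls at C4 to C6). Each is bonded through its C2 oxygen to C1 of a 2,6-dioxygenated ring (C, E, G), so one module, phenol 11, serves three times.
3. Four ether bonds (A–O–B, C–O–D, E–O–F, G–O–H) are cut to phenol plus arylboronic acid (Chan–Lam coupling). The boron is placed at C4 of rings C, E and G by sterically governed C–H borylation, growing the chain from A to H.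
4. The module ring is the only ring built: its C1–C2 bond forms by thermal ring expansion of a squarate-derived 4-methoxy-4-[(Z)-2-aryloxyvinyl]cyclobutenone (8). The hindered B–O–C type ether is made beforehand as an enol ether from 2,6-dimethoxyphenol and trichloroethylene.
5. Ring order: the module ring (step 4) first, then ring A, module (D+E), module (F+G) and ring H are appended.

Key step: step 4

Assumption: the target has no stereocentre and its diaryl ether axes are taken as freely rotating, so the only stereochemical task is the Z enol ether of 8. In the copper couplings O2 is the terminal oxidant (reduced to water) and Cu(OAc)2 returns to divalent copper, so boric acid is the only co-product.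

**Route**

Step 1
Reactants: 1 2,6-dimethoxyphenol; 2 trichloroethylene
Product: 3 2-[(E)-1,2-dichloroethenoxy]-1,3-dimethoxybenzene
Conditions: K2CO3 (2 equiv), 2 (1.5 equiv), DMF, 70 °C
Reagents that add atoms: none
Why: Base turns trichloroethylene into dichloroacetylene in the flask and anti addition of the phenoxide should give the (E)-1,2-dichlorovinyl ether, the standard entry to aryl ynol ethers (addition–elimination vinylation of a phenol).

Step 2
Reactants: 3 2-[(E)-1,2-dichloroethenoxy]-1,3-dimethoxybenzene; 4 dimethyl squarate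
Product: 7 4-[(2,6-dimethoxyphenoxy)ethynyl]-2,3,4-trimethoxycyclobut-2-en-1-one (racemic), via lithium aryloxyacetylide 5 (not isolated), via lithium cyclobutenolate 6 (not isolated)
Conditions: n-BuLi (2.05 equiv), THF, −78 to −40 °C; then 4 (1.2 equiv), THF, −78 °C; then MeOTf (1.5 equiv), −78 to 0 °C
Reagents that add atoms: methyl trifluoromethanesulfonate COS(=O)(=O)C(F)(F)F
Why: Dehydrochlorination and lithium–chlorine exchange should give the aryloxyacetylide, which adds 1,2 to one of the two equivalent squarate carbonyls, and the tertiary alkoxide is O-methylated in the flask (acetylide addition to a squarate ester with alkoxide trapping); the new sp3 carbon is racemic and needs no control because step 4 destroys it.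

Step 3
Reactants: 7 4-[(2,6-dimethoxyphenoxy)ethynyl]-2,3,4-trimethoxycyclobut-2-en-1-one
Product: 8 4-[(Z)-2-(2,6-dimethoxyphenoxy)ethenyl]-2,3,4-trimethoxycyclobut-2-en-1-one (racemic)
Conditions: H2 (1 atm), Pd/CaCO3 poisoned with Pb(OAc)2 (Lindlar catalyst), quinoline, EtOAc, 0 °C to rt; chromatography on Et3N-washed silica, kept below 30 °C
Reagents that add atoms: none
Why: Syn delivery of hydrogen on the poisoned palladium surface should stop at the Z enol ether (Lindlar semihydrogenation, long used on alkoxyethynyl carbinol derivatives), while the tetrasubstituted vinylogous ester alkene of the four-membered ring is inert.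

Step 4
Reactants: 8 4-[(Z)-2-(2,6-dimethoxyphenoxy)ethenyl]-2,3,4-trimethoxycyclobut-2-en-1-one
Product: 11 2-(2,6-dimethoxyphenoxy)-4,5,6-trimethoxyphenol, via dienylketene 9 (not isolated), via cyclohexadienone 10 (not isolated)
Conditions: degassed p-xylene (0.02 M), 130 °C, argon
Reagents that add atoms: none
Why: Heating should open the cyclobutenone by conrotatory four-electron cleavage of the C1–C4 bond to dienylketene 9, whose ketene carbon bonds to the aryloxy-bearing vinyl carbon in a six-electron electrocyclization (the future C1–C2 bond of ring B) to give cyclohexa-2,4-dienone 10, and enolization then aromatizes this to phenol 11. The closest known reaction type is the Moore rearrangement of squarate-derived 4-alkenyl-4-alkoxycyclobutenones to mono-protected hydroquinones. The single ring formed, the pentaoxygenated benzene, is closed by thermal disrotatory six-electron electrocyclic closure of the ketene-terminated triene, not by an ionic cyclization. No stereocentre is created, since the racemic sp3 carbon of 8 and the transient sp3 carbon of 10 both end as sp2 ring carbons and the Z geometry of the enol ether is erased. The step needs torquoselectivity and oxygen differentiation: the donor methoxy group on the sp3 carbon should rotate outward in the ring opening, which turns the vinyl arm inward and cis to the ketene, and because the carbinol oxygen is already a methyl ether only the former ketene oxygen appears as a free hydroxyl at C1, flanked by the C2 aryl ether and the C6 methoxy group. The squarate supplies C1 and C4 to C6 with their oxygens, the enol ether supplies C2 with its aryl ether and the lone C3 hydrogen, and high dilution without nucleophiles should keep the ketene from dimerizing or being trapped before it closes.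

Step 5
Reactants: 11 2-(2,6-dimethoxyphenoxy)-4,5,6-trimethoxyphenol; 12 3,5-dimethoxyphenylboronic acid
Product: 13 trimer A–B–C heptamethyl ether, 1-(2,6-dimethoxyphenoxy)-2-(3,5-dimethoxyphenoxy)-3,4,5-trimethoxybenzene
Conditions: Cu(OAc)2 (1.0 equiv), pyridine (5 equiv), 12 (2.5 equiv), 4 Å MS, CH2Cl2, O2 (1 atm), rt
Reagents that add atoms: none
Why: Chan–Lam coupling transfers the unhindered 3,5-dimethoxyphenyl group from boron to the phenol oxygen through a copper aryl phenoxide, a process that tolerates phenols with two ortho substituents when the boronic acid has none.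

Step 6
Reactants: 13 trimer A–B–C heptamethyl ether
Product: 15 trimer boronic acid (B(OH)2 at C4 of ring C), via trimer pinacol boronate 14 (not isolated)
Conditions: [Ir(OMe)(cod)]2 (2 mol%), 4,4'-di-tert-butyl-2,2'-bipyridine (4 mol%), B2pin2 (1.0 equiv), THF, 80 °C; then NaIO4 (3 equiv), THF/H2O 4:1, rt; then 1 M HCl, rt
Reagents that add atoms: bis(pinacolato)diboron CC1(C)OB(OC1(C)C)B2OC(C)(C)C(C)(C)O2; water O
Why: Iridium-catalysed aromatic C–H borylation is sterically governed and C4–H of ring C is the only aryl hydrogen without an ortho substituent (every hydrogen on rings A and B lies between two oxygens, and H3/H5 of ring C are ortho to methoxy), after which periodate cleaves the pinacol ester to the boronic acid (one-pot borylation and oxidative hydrolysis).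

Step 7
Reactants: 15 trimer boronic acid; 11 2-(2,6-dimethoxyphenoxy)-4,5,6-trimethoxyphenol
Product: 16 pentamer A–E dodecamethyl ether
Conditions: Cu(OAc)2 (1.0 equiv), pyridine (5 equiv), 11 (1.5 equiv), 4 Å MS, CH2Cl2, O2 (1 atm), rt
Reagents that add atoms: none
Why: Chan–Lam coupling as in step 5, with the electron-rich boronic acid (no ortho substituent) arylating the module phenol to form the C–O–D ether.

Step 8
Reactants: 16 pentamer A–E dodecamethyl ether
Product: 18 pentamer boronic acid (B(OH)2 at C4 of ring E), via pentamer pinacol boronate 17 (not isolated)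
Conditions: [Ir(OMe)(cod)]2 (2 mol%), 4,4'-di-tert-butyl-2,2'-bipyridine (4 mol%), B2pin2 (1.0 equiv), THF, 80 °C; then NaIO4 (3 equiv), THF/H2O 4:1, rt; then 1 M HCl, rt
Reagents that add atoms: bis(pinacolato)diboron CC1(C)OB(OC1(C)C)B2OC(C)(C)C(C)(C)O2; water O
Why: Sterically governed C–H borylation as in step 6; ring C is now flanked on both remaining hydrogens by oxygen, so C4–H of the new terminal ring E is again the only unhindered aryl C–H.

Step 9
Reactants: 18 pentamer boronic acid; 11 2-(2,6-dimethoxyphenoxy)-4,5,6-trimethoxyphenol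
Product: 19 heptamer A–G heptadecamethyl ether
Conditions: Cu(OAc)2 (1.0 equiv), pyridine (5 equiv), 11 (1.5 equiv), 4 Å MS, CH2Cl2, O2 (1 atm), rt
Reagents that add atoms: none
Why: Chan–Lam coupling as in step 7, forming the E–O–F ether with the third copy of the module.

Step 10
Reactants: 19 heptamer A–G heptadecamethyl ether
Product: 21 heptamer boronic acid (B(OH)2 at C4 of ring G), via heptamer pinacol boronate 20 (not isolated)
Conditions: [Ir(OMe)(cod)]2 (3 mol%), 4,4'-di-tert-butyl-2,2'-bipyridine (6 mol%), B2pin2 (1.0 equiv), THF, 80 °C; then NaIO4 (3 equiv), THF/H2O 4:1, rt; then 1 M HCl, rt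
Reagents that add atoms: bis(pinacolato)diboron CC1(C)OB(OC1(C)C)B2OC(C)(C)C(C)(C)O2; water O
Why: Sterically governed C–H borylation as in steps 6 and 8, directed to the only aryl C–H without an ortho substituent, C4–H of terminal ring G.

Step 11
Reactants: 21 heptamer boronic acid; 22 2,4,6-trimethoxyphenol
Product: 23 octamer A–H icosamethyl ether
Conditions: Cu(OAc)2 (1.0 equiv), pyridine (5 equiv), 22 (2 equiv), 4 Å MS, CH2Cl2, O2 (1 atm), rt
Reagents that add atoms: none
Why: Chan–Lam coupling of the unhindered boronic acid with the 2,6-dimethoxy-flanked phenol closes the last ether (G–O–H) in the same way as steps 5, 7 and 9.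

Step 12
Reactants: 23 octamer A–H icosamethyl ether
Product: 24 target octamer (CNP0319661.0)
Conditions: BBr3 (60 equiv), CH2Cl2, −78 °C to rt; MeOH quench at −78 °C, degassed H2O; work-up under argon, Sephadex LH-20 (MeOH)
Reagents that add atoms: none
Why: Each aryl methyl ether complexes to boron and is cleaved at the methyl carbon by bromide (Lewis acid O-demethylation), while the seven diaryl ether bonds join two sp2 carbons and offer no such site.

**Compound list**

1 | 2,6-dimethoxyphenol | COc1cccc(OC)c1O | starting material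
2 | trichloroethylene | ClC=C(Cl)Cl | starting material
3 | 2-[(E)-1,2-dichloroethenoxy]-1,3-dimethoxybenzene | COc1cccc(OC)c1O/C(Cl)=C\Cl | intermediate
4 | dimethyl squarate (3,4-dimethoxycyclobut-3-ene-1,2-dione) | COC1=C(OC)C(=O)C1=O | starting material
5 | lithium (2,6-dimethoxyphenoxy)acetylide | [Li]C#COc1c(OC)cccc1OC | intermediate
6 | lithium 1-[(2,6-dimethoxyphenoxy)ethynyl]-2,3-dimethoxy-4-oxocyclobut-2-en-1-olate (racemic) | [Li]OC1(C#COc2c(OC)cccc2OC)C(OC)=C(OC)C1=O | intermediate
7 | 4-[(2,6-dimethoxyphenoxy)ethynyl]-2,3,4-trimethoxycyclobut-2-en-1-one (racemic) | COC1=C(OC)C(OC)(C#COc2c(OC)cccc2OC)C1=O | intermediate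
8 | 4-[(Z)-2-(2,6-dimethoxyphenoxy)ethenyl]-2,3,4-trimethoxycyclobut-2-en-1-one (racemic) | COC1=C(OC)C(OC)(/C=C\Oc2c(OC)cccc2OC)C1=O | intermediate
9 | (3Z,5Z)-6-(2,6-dimethoxyphenoxy)-2,3,4-trimethoxyhexa-1,3,5-trien-1-one (dienylketene) | O=C=C(OC)/C(OC)=C(OC)\C=C/Oc1c(OC)cccc1OC | intermediate
10 | 6-(2,6-dimethoxyphenoxy)-2,3,4-trimethoxycyclohexa-2,4-dien-1-one (racemic) | O=C1C(Oc2c(OC)cccc2OC)C=C(OC)C(OC)=C1OC | intermediate
11 | 2-(2,6-dimethoxyphenoxy)-4,5,6-trimethoxyphenol (module) | Oc1c(Oc2c(OC)cccc2OC)cc(OC)c(OC)c1OC | intermediate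
12 | 3,5-dimethoxyphenylboronic acid | COc1cc(OC)cc(B(O)O)c1 | starting material
13 | trimer A–B–C heptamethyl ether | COc1cc(OC)cc(Oc2c(Oc3c(OC)cccc3OC)cc(OC)c(OC)c2OC)c1 | intermediate
14 | trimer pinacol boronate (Bpin at C4 of ring C) | COc1cc(OC)cc(Oc2c(Oc3c(OC)cc(B4OC(C)(C)C(C)(C)O4)cc3OC)cc(OC)c(OC)c2OC)c1 | intermediate
15 | trimer boronic acid (B(OH)2 at C4 of ring C) | COc1cc(OC)cc(Oc2c(Oc3c(OC)cc(B(O)O)cc3OC)cc(OC)c(OC)c2OC)c1 | intermediate
16 | pentamer A–E dodecamethyl ether | COc1cc(OC)cc(Oc2c(Oc3c(OC)cc(Oc4c(Oc5c(OC)cccc5OC)cc(OC)c(OC)c4OC)cc3OC)cc(OC)c(OC)c2OC)c1 | intermediate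
17 | pentamer pinacol boronate (Bpin at C4 of ring E) | COc1cc(OC)cc(Oc2c(Oc3c(OC)cc(Oc4c(Oc5c(OC)cc(B6OC(C)(C)C(C)(C)O6)cc5OC)cc(OC)c(OC)c4OC)cc3OC)cc(OC)c(OC)c2OC)c1 | intermediate
18 | pentamer boronic acid (B(OH)2 at C4 of ring E) | COc1cc(OC)cc(Oc2c(Oc3c(OC)cc(Oc4c(Oc5c(OC)cc(B(O)O)cc5OC)cc(OC)c(OC)c4OC)cc3OC)cc(OC)c(OC)c2OC)c1 | intermediate
19 | heptamer A–G heptadecamethyl ether | COc1cc(OC)cc(Oc2c(Oc3c(OC)cc(Oc4c(Oc5c(OC)cc(Oc6c(Oc7c(OC)cccc7OC)cc(OC)c(OC)c6OC)cc5OC)cc(OC)c(OC)c4OC)cc3OC)cc(OC)c(OC)c2OC)c1 | intermediate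
20 | heptamer pinacol boronate (Bpin at C4 of ring G) | COc1cc(OC)cc(Oc2c(Oc3c(OC)cc(Oc4c(Oc5c(OC)cc(Oc6c(Oc7c(OC)cc(B8OC(C)(C)C(C)(C)O8)cc7OC)cc(OC)c(OC)c6OC)cc5OC)cc(OC)c(OC)c4OC)cc3OC)cc(OC)c(OC)c2OC)c1 | intermediate
21 | heptamer boronic acid (B(OH)2 at C4 of ring G) | COc1cc(OC)cc(Oc2c(Oc3c(OC)cc(Oc4c(Oc5c(OC)cc(Oc6c(Oc7c(OC)cc(B(O)O)cc7OC)cc(OC)c(OC)c6OC)cc5OC)cc(OC)c(OC)c4OC)cc3OC)cc(OC)c(OC)c2OC)c1 | intermediate
22 | 2,4,6-trimethoxyphenol | COc1cc(OC)c(O)c(OC)c1 | starting material
23 | octamer A–H icosamethyl ether | COc1cc(OC)cc(Oc2c(Oc3c(OC)cc(Oc4c(Oc5c(OC)cc(Oc6c(Oc7c(OC)cc(Oc8c(OC)cc(OC)cc8OC)cc7OC)cc(OC)c(OC)c6OC)cc5OC)cc(OC)c(OC)c4OC)cc3OC)cc(OC)c(OC)c2OC)c1 | intermediate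
24 | target octamer CNP0319661.0 | Oc1cc(O)cc(Oc2c(Oc3c(O)cc(Oc4c(Oc5c(O)cc(Oc6c(Oc7c(O)cc(Oc8c(O)cc(O)cc8O)cc7O)cc(O)c(O)c6O)cc5O)cc(O)c(O)c4O)cc3O)cc(O)c(O)c2O)c1 | target

**Step count**

Total: 12 steps. Longest linear sequence: 12 steps (from 1 through steps 1 to 12); module 11 is prepared once in steps 1 to 4 and used in steps 5, 7 and 9.

**Steps most likely to fail**

Step 4 (key step). The Z aryloxy group points into the forming ring, so the six-electron closure may be slow, and the dienylketene may then dimerize or be trapped; torquoselectivity could also erode. The fallback sets out from 1 and comes back at 11. Chan–Lam coupling of 1 with purchased 3,4,5-trimethoxyphenylboronic acid (Cu(OAc)2, pyridine, 4 Å MS, CH2Cl2, O2) should give 5-(2,6-dimethoxyphenoxy)-1,2,3-trimethoxybenzene F1. Directed ortho-lithiation with n-BuLi/TMEDA in THF at 0 °C should occur at the ring position lying between the aryl ether oxygen and a methoxy group (the two such positions are equivalent), giving the aryllithium F2. Trapping with B(OMe)3 should give the dimethyl arylboronate F3, which is oxidized in the same flask with H2O2/NaOH to 11.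

Step 7. The O-arylation of the phenol with two ortho substituents is slow, and protodeboronation, oxidation or homocoupling of the precious boronic acid may outrun it. The fallback sets out from 15 and comes back at 16. Bromodeboronation of 15 with CuBr2 in MeOH/H2O at 80 °C should give the trimer aryl bromide F4. Ullmann-type coupling of this bromide with 11 (CuI, picolinic acid, K3PO4, DMSO, 90 °C), a system suited to hindered phenols, should give 16 without an oxidant.

Step 12. Cleavage of twenty methyl ethers may stop short, and the pyrogallol-type rings B, D and F may be oxidized during isolation of the free polyphenol. The fallback sets out from 23 and comes back at 24. After BBr3 cleavage as in step 12, the crude polyphenol is not isolated but acetylated at once (Ac2O, pyridine, DMAP, rt) to the octamer icosaacetate F5. This is stable to air and can be separated by chromatography from under-cleaved material, which is resubmitted. Acid methanolysis of F5 (1.25 M HCl in degassed MeOH, 40 °C, argon) should then release 24 without exposing phenolates to air.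

**Further compounds**

F1 | step 4 | 5-(2,6-dimethoxyphenoxy)-1,2,3-trimethoxybenzene | COc1cc(Oc2c(OC)cccc2OC)cc(OC)c1OC
F2 | step 4 | [6-(2,6-dimethoxyphenoxy)-2,3,4-trimethoxyphenyl]lithium | [Li]c1c(Oc2c(OC)cccc2OC)cc(OC)c(OC)c1OC
F3 | step 4 | dimethyl [6-(2,6-dimethoxyphenoxy)-2,3,4-trimethoxyphenyl]boronate | COB(OC)c1c(Oc2c(OC)cccc2OC)cc(OC)c(OC)c1OC
F4 | step 7 | trimer aryl bromide (Br at C4 of ring C) | COc1cc(OC)cc(Oc2c(Oc3c(OC)cc(Br)cc3OC)cc(OC)c(OC)c2OC)c1
F5 | step 12 | octamer A–H icosaacetate | CC(=O)Oc1cc(OC(C)=O)cc(Oc2c(Oc3c(OC(C)=O)cc(Oc4c(Oc5c(OC(C)=O)cc(Oc6c(Oc7c(OC(C)=O)cc(Oc8c(OC(C)=O)cc(OC(C)=O)cc8OC(C)=O)cc7OC(C)=O)cc(OC(C)=O)c(OC(C)=O)c6OC(C)=O)cc5OC(C)=O)cc(OC(C)=O)c(OC(C)=O)c4OC(C)=O)cc3OC(C)=O)cc(OC(C)=O)c(OC(C)=O)c2OC(C)=O)c1
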